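Remark: atom labels C1–C15 follow germacrane numbering (ring C1–C10; C14 on C10, C15 on C4; lactone oxygen on C6, C11 on C7, C12 the lactone carbonyl, C13 on C11). The target is read as (3S,6S,7S,9R,11R) with 1(10)Z and 4Z olefins. Compound numbers are plain numbers; atoms carry the prefix C. (R)-Carvone and methyl (S)-3-hydroxy-2-methylpropanoate are taken as commercial.

## The problem

The target is a cis,cis-germacranolide: a cyclodeca-1(10),4-diene in which both trisubstituted ring olefins (C1=C10 and C4=C5) are Z, trans-fused at C6–C7 to an α-methyl-γ-lactone, with allylic acetates at C3 and C9. A ten-membered carbocycle closes slowly end to end, and any closure must also deliver or tolerate two Z trisubstituted olefins. Of the five stereocentres, C6, C7 and C11 are contiguous and can control each other, whereas C3 and C9 are isolated allylic carbinols that the lactone cannot reach by simple relay. C11 carries its methyl cis to C8, an arrangement liable to epimerise at an enolisable lactone, so it should be fixed early and kept from base once the lactone exists. The unit C10=C1–C2–C3(O)–C4=C5 is a 3-oxy-1,5-diene, so a free C3 alkoxide of the finished ring must be avoided; the allylic esters and the lactone also exclude strong acid, strong nucleophiles and late hydride reagents. The feature used here: with C9 as a ketone, C9(=O)–C8–C7–C6–C5=C4 is a cyclodec-5-en-1-one, the product pattern of an oxy-Cope ring expansion. The rest of the ring, C9–C10(C14)=C1–C2–C3(O)–C4, then closes to a 5-oxy-2-methylcyclohex-2-enone (ring A), which holds C1=C10 Z by ring size and is available from carvone.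

## Retrosynthesis

**25 to 24 (C3–O acetate).** The C3 acetate is cut with inversion: Mitsunobu esterification of the 3R alcohol 24 with acetic acid. This is preferred to plain acetylation because the favoured chair of the key step gives the 3R series (see below); inversion and acetylation then cost one step. The forward reaction must be a clean SN2 displacement at an allylic carbinol.

**24 to 22 and 21 (lactone C12–O6).** The lactone is cut to the 1,4-diol of triol 22, to be closed by oxidation of the primary alcohol. Against an ester enolate route, this never exposes C11 to base, so its configuration is simply carried. Triol 22 comes from tris-silyl ether 21, in which the C9 acetate is already in place.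

**21 to 20 and 19 (C9–H).** The C9 carbinol is cut to ketone 19. C9 sits between C8H2 and an α-methyl alkenyl group, the large/small pattern that a Corey–Bakshi–Shibata reduction reads well, so C9 is set by the reagent, not by an unpredictable ring conformation.

**19 to 16 (C6–C7 cut, C4–C9 rejoined).** This is the key disconnection: an anionic oxy-Cope rearrangement in reverse. Against end-to-end closures, it replaces a ten-membered ring closure by a four-carbon ring expansion of a cyclohexenol. It also makes the C4=C5 olefin and the C6/C7 stereocentres in the same event. Precursor 16 has only ring A and two E alkenyl arms. The forward reaction must pass through the chair in which C3 is axial on the six-atom array (Z olefin). That chair needs the C3 silyloxy group equatorial and cis to C15, and chirality transfer then gives 6S,7S only from the 3R ring; hence C3 is carried as R and inverted at the end.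

**16 to 10 and 14 (C8–C9).** The tertiary carbinol is cut to enone 10 and alkenyl iodide 14, joined through alkenyllithium 15. The addition must come anti to the axial C15 methyl, so that the two alkenyl arms are cis.

**10 to 9, 7, 6 and 5 (C4 substituents).** The enol ether of 10 is the E silyl enol ether of aldehyde 9, which comes from allyl ketone 7 by oxidative cleavage through diol 8. The quaternary centre C4 is made by two enolate alkylations of 5 (methyl, giving 6, then allyl), each anti to the C3 silyloxy group; the second fixes C15 cis to OTBS.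

**5 to 1 (C3–O).** Enone 5 comes from (R)-carvone 1 by Criegee degradation of the isopropenyl group through hydroperoxide 2 to acetate 3, methanolysis to 4 and silylation. C3 is thus bought, and it controls C4, C9, C6 and C7 in turn.

**14 to 11 (C7=C8).** Iodide 14 comes from the (S)-Roche ester 11 through silyl ether 12 and aldehyde 13 by Takai olefination; C11 is bought with it.

## Roads not taken

**Alternative 1:** the most obvious cut is C9–C10. The forward key step is an intramolecular Nozaki–Hiyama–Kishi reaction (CrCl2, NiCl2 cat.) of seco aldehyde/(Z)-iodoalkene A1. This closure forms one bond and one stereocentre (C9), whose sense would depend on an unknown ring conformation. A1 must already contain both Z trisubstituted olefins and four stereocentres, each made separately on an open chain. The chosen plan gets the ring, one Z olefin and two stereocentres from a cyclohexenol in one step, and takes the other Z olefin from a six-membered ring.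

**Alternative 2:** cut C4–C9 ionically. The forward key step is a Wharton–Grob fragmentation of cis-fused decalin A2 (C9 tertiary alkoxide, C5 mesylate, lactone already on ring B). The Z olefin would be stereospecific, but A2 needs seven stereocentres, three of which (C4, C5, C9) are made only to be destroyed. The C7 side chain must also be placed on the concave face of the cis-decalin, against the usual course of additions. The chosen plan breaks the same bond pericyclically and uses the breaking to make C6–C7 with its two stereocentres.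

**Alternative 3:** cut C6–C7 with the lactone. The forward key step is an intramolecular Barbier-type 2-(alkoxycarbonyl)allylation (CrCl2 or Zn) of aldehyde/allylic bromide A3, followed by lactonisation and hydrogenation of the α-methylene lactone. It closes the ring and sets C6/C7, but the (Z)-enal of A3 is prone to Z-to-E isomerisation. C11 would need a chemoselective and face-selective hydrogenation beside two trisubstituted olefins. Both Z olefins and C3 and C9 must again be built on the open chain.

Key step: step 12

## Route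

Step 1
Reactants: 1 (R)-carvone
Product: 3 (5R)-5-acetoxy-2-methylcyclohex-2-en-1-one, via methoxy hydroperoxide 2 (not isolated)
Conditions: O3, CH2Cl2–MeOH, −78 °C; then Ac2O, Et3N, 4-(dimethylamino)pyridine (cat.), −78 °C → rt
Reagents that add atoms: ozone, [O-][O+]=O; methanol, CO
Why: Ozone cleaves the electron-rich isopropenyl group and spares the enone; methanol traps the carbonyl oxide as 2, and acylation of the hydroperoxide triggers the Criegee rearrangement, in which the ring carbon migrates to oxygen with retention. The isopropenyl carbon and its methyl become the acetyl group of 3.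

Step 2
Reactants: 3 (5R)-5-acetoxy-2-methylcyclohex-2-en-1-one
Product: 4 (5R)-5-hydroxy-2-methylcyclohex-2-en-1-one
Conditions: K2CO3 (cat.), MeOH, 0 °C
Reagents that add atoms: none
Why: Base-catalysed transesterification at 0 °C should free the alcohol before β-elimination to the phenol can compete; the stereocentre is not touched.

Step 3
Reactants: 4 (5R)-5-hydroxy-2-methylcyclohex-2-en-1-one
Product: 5 (5R)-5-(tert-butyldimethylsilyloxy)-2-methylcyclohex-2-en-1-one
Conditions: t-BuMe2SiCl, imidazole, DMF, rt
Reagents that add atoms: tert-butyldimethylsilyl chloride, CC(C)(C)[Si](C)(C)Cl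
Why: Standard silylation of a secondary alcohol; the silyl ether is the steric control element for the next four C–C bond formations.

Step 4
Reactants: 5 (5R)-5-(tert-butyldimethylsilyloxy)-2-methylcyclohex-2-en-1-one
Product: 6 (5R,6S)-5-(tert-butyldimethylsilyloxy)-2,6-dimethylcyclohex-2-en-1-one
Conditions: LiN(iPr)2, THF, −78 °C; MeI, −78 → −40 °C
Reagents that add atoms: iodomethane, CI
Why: Kinetic α′-deprotonation (C4) and enolate methylation, expected trans to OTBS; the configuration at C4 is of no consequence here because the next step re-forms the enolate.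

Step 5
Reactants: 6 (5R,6S)-5-(tert-butyldimethylsilyloxy)-2,6-dimethylcyclohex-2-en-1-one
Product: 7 (5R,6S)-6-allyl-5-(tert-butyldimethylsilyloxy)-2,6-dimethylcyclohex-2-en-1-one
Conditions: LiN(iPr)2, THF, −78 °C; allyl bromide, DMPU, −78 → −30 °C
Reagents that add atoms: allyl bromide, C=CCBr
Why: Diastereoselective α-alkylation of the fully substituted α′-enolate: allyl bromide should enter anti to the adjacent C3 silyloxy group, which sets the quaternary centre C4 with the allyl group trans and C15 cis to OTBS.

Step 6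
Reactants: 7 (5R,6S)-6-allyl-5-(tert-butyldimethylsilyloxy)-2,6-dimethylcyclohex-2-en-1-one
Product: 9 2-[(1S,6R)-6-(tert-butyldimethylsilyloxy)-1,3-dimethyl-2-oxocyclohex-3-en-1-yl]acetaldehyde, via diol 8 (not isolated)
Conditions: OsO4 (cat.), NaIO4, 2,6-lutidine, dioxane–H2O, rt
Reagents that add atoms: sodium periodate, [Na+].[O-][I](=O)(=O)=O
Why: Lemieux–Johnson cleavage: OsO4 dihydroxylates the monosubstituted olefin much faster than the electron-poor enone, and periodate cleaves diol 8 to the aldehyde.

Step 7
Reactants: 9 2-[(1S,6R)-6-(tert-butyldimethylsilyloxy)-1,3-dimethyl-2-oxocyclohex-3-en-1-yl]acetaldehyde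
Product: 10 (5R,6S)-5-(tert-butyldimethylsilyloxy)-2,6-dimethyl-6-[(E)-2-(triisopropylsilyloxy)ethenyl]cyclohex-2-en-1-one
Conditions: iPr3SiOSO2CF3, Et3N, CH2Cl2, −78 °C → rt
Reagents that add atoms: triisopropylsilyl triflate, CC(C)[Si](OS(=O)(=O)C(F)(F)F)(C(C)C)C(C)C
Why: Soft enolisation of the aldehyde (silyl triflate and amine); the ketone has no α-hydrogen on the C4 side. The E enol ether is expected because the Z isomer would hold OSi(iPr)3 cis to the quaternary carbon C4; any Z isomer is removed here, since it would give the C6 epimer in step 12.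

Step 8
Reactants: 11 methyl (S)-3-hydroxy-2-methylpropanoate
Product: 12 methyl (S)-3-(tert-butyldimethylsilyloxy)-2-methylpropanoate
Conditions: t-BuMe2SiCl, imidazole, CH2Cl2, rt
Reagents that add atoms: tert-butyldimethylsilyl chloride, CC(C)(C)[Si](C)(C)Cl
Why: Standard silylation of the primary alcohol of the Roche ester, which carries the future C11 stereocentre.

Step 9
Reactants: 12 methyl (S)-3-(tert-butyldimethylsilyloxy)-2-methylpropanoate
Product: 13 (S)-3-(tert-butyldimethylsilyloxy)-2-methylpropanal
Conditions: i-Bu2AlH, CH2Cl2, −78 °C; aqueous work-up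
Reagents that add atoms: none
Why: Partial reduction of the ester through the aluminium hemiacetal, stable at −78 °C; the α-stereocentre is not enolised.

Step 10
Reactants: 13 (S)-3-(tert-butyldimethylsilyloxy)-2-methylpropanal
Product: 14 tert-butyl{[(2R,3E)-4-iodo-2-methylbut-3-en-1-yl]oxy}dimethylsilane
Conditions: CrCl2, CHI3, THF, 0 °C → rt
Reagents that add atoms: iodoform, IC(I)I
Why: Takai olefination should give the E iodoalkene from the α-branched aldehyde without epimerisation.

Step 11
Reactants: 14 tert-butyl{[(2R,3E)-4-iodo-2-methylbut-3-en-1-yl]oxy}dimethylsilane; 10 (5R,6S)-5-(tert-butyldimethylsilyloxy)-2,6-dimethyl-6-[(E)-2-(triisopropylsilyloxy)ethenyl]cyclohex-2-en-1-one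
Product: 16 (1S,5R,6S)-5-(tert-butyldimethylsilyloxy)-1-[(1E,3R)-4-(tert-butyldimethylsilyloxy)-3-methylbut-1-en-1-yl]-2,6-dimethyl-6-[(E)-2-(triisopropylsilyloxy)ethenyl]cyclohex-2-en-1-ol, via alkenyllithium 15 (not isolated)
Conditions: t-BuLi (2 equiv), Et2O, −78 °C; then 10, THF, −78 → −40 °C; aq. NH4Cl
Reagents that add atoms: none
Why: Iodine–lithium exchange with retention of olefin geometry, then 1,2-addition of the alkenyllithium to the enone carbonyl. In the half-chair with equatorial OTBS the C15 methyl is axial, so attack anti to it should place the new alkenyl group cis to the enol-ether arm and the hydroxyl cis to C15.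

Step 12
Reactants: 16 (1S,5R,6S)-5-(tert-butyldimethylsilyloxy)-1-[(1E,3R)-4-(tert-butyldimethylsilyloxy)-3-methylbut-1-en-1-yl]-2,6-dimethyl-6-[(E)-2-(triisopropylsilyloxy)ethenyl]cyclohex-2-en-1-ol
Product: 19 (2Z,5R,6Z,8S,9S)-5-(tert-butyldimethylsilyloxy)-9-[(2R)-1-(tert-butyldimethylsilyloxy)propan-2-yl]-2,6-dimethyl-8-(triisopropylsilyloxy)cyclodeca-2,6-dien-1-one, via potassium alkoxide 17 (not isolated), via potassium dienolate 18 (not isolated)
Conditions: KH, 18-crown-6, THF, 0 °C → rt; then aq. NH4Cl, −78 °C
Reagents that add atoms: none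
Why: KH gives potassium alkoxide 17, whose C7=C8–C9(O−)–C4–C5=C6 unit is a 3-oxido-1,5-diene; the anionic oxy-Cope [3,3] shift forms C6–C7 while C4–C9 breaks and leaves dienolate 18, which is protonated at C8 on quench. The closest known reaction type is the anionic oxy-Cope ring expansion of cis-1,2-dialkenylcyclohexanols to cyclodec-5-en-1-ones. The ten-membered ring is therefore not closed end to end: it arises by four-carbon ring expansion of ring A through a six-atom chair. C6 and C7 are set by chirality transfer from C4 and C9; since both alkenes are E, OSi(iPr)3 and the C11 side chain are equatorial on the chair and the (6S,7S) pair should result. The new C4=C5 bond should be Z because C3 takes the axial and C15 the equatorial site of the chair in the ring-A half-chair in which 16 is formed (C3–OTBS and the C9 oxide equatorial, C8 axial). The selectivity needed is this chair over the ring-flipped chair, which would give the E olefin and the opposite C6/C7 pair; it is secured by the cis-1,3 relation of the C3 and C9 oxygens, which would be syn-diaxial in the flipped chair. The second 1,5-diene, through C1=C10, cannot react because the equatorial enol-ether arm cannot reach C1.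

Step 13
Reactants: 19 (2Z,5R,6Z,8S,9S)-5-(tert-butyldimethylsilyloxy)-9-[(2R)-1-(tert-butyldimethylsilyloxy)propan-2-yl]-2,6-dimethyl-8-(triisopropylsilyloxy)cyclodeca-2,6-dien-1-one
Product: 20 (1R,2Z,5R,6Z,8S,9S)-5-(tert-butyldimethylsilyloxy)-9-[(2R)-1-(tert-butyldimethylsilyloxy)propan-2-yl]-2,6-dimethyl-8-(triisopropylsilyloxy)cyclodeca-2,6-dien-1-ol
Conditions: (S)-2-methyl-CBS-oxazaborolidine [(S)-1-methyl-3,3-diphenyltetrahydro-1H,3H-pyrrolo[1,2-c][1,3,2]oxazaborole] (0.2 equiv), catecholborane, toluene, −78 °C
Reagents that add atoms: none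
Why: Corey–Bakshi–Shibata reduction: the α-methyl alkenyl side (C10) is the large and C8H2 the small group, so the (S)-catalyst should give the 9R carbinol under reagent control. Catecholborane at −78 °C should leave the trisubstituted olefins alone.

Step 14
Reactants: 20 (1R,2Z,5R,6Z,8S,9S)-5-(tert-butyldimethylsilyloxy)-9-[(2R)-1-(tert-butyldimethylsilyloxy)propan-2-yl]-2,6-dimethyl-8-(triisopropylsilyloxy)cyclodeca-2,6-dien-1-ol
Product: 21 (1R,2Z,5R,6Z,8S,9S)-5-(tert-butyldimethylsilyloxy)-9-[(2R)-1-(tert-butyldimethylsilyloxy)propan-2-yl]-2,6-dimethyl-8-(triisopropylsilyloxy)cyclodeca-2,6-dien-1-yl acetate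
Conditions: Ac2O, pyridine, 4-(dimethylamino)pyridine (cat.), CH2Cl2, 0 °C → rt
Reagents that add atoms: acetic anhydride, CC(=O)OC(C)=O
Why: Acylation of the only free hydroxyl; the C9 acetate of the target is installed with retention.

Step 15
Reactants: 21 (1R,2Z,5R,6Z,8S,9S)-5-(tert-butyldimethylsilyloxy)-9-[(2R)-1-(tert-butyldimethylsilyloxy)propan-2-yl]-2,6-dimethyl-8-(triisopropylsilyloxy)cyclodeca-2,6-dien-1-yl acetate
Product: 22 (1R,2Z,5R,6Z,8S,9S)-5,8-dihydroxy-9-[(2R)-1-hydroxypropan-2-yl]-2,6-dimethylcyclodeca-2,6-dien-1-yl acetate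
Conditions: Bu4NF, AcOH, THF, 0 °C → rt
Reagents that add atoms: none
Why: Fluoride cleaves the three silyl ethers; buffering with acetic acid should keep the acetate in place and avoid a free alkoxide at C3 (oxy-Cope liability of the 3-oxy-1,5-diene).

Step 16
Reactants: 22 (1R,2Z,5R,6Z,8S,9S)-5,8-dihydroxy-9-[(2R)-1-hydroxypropan-2-yl]-2,6-dimethylcyclodeca-2,6-dien-1-yl acetate
Product: 24 (3R,6S,7S,9R,11R)-9-acetoxy-3-hydroxygermacra-1(10)Z,4Z-dien-12,6-olide, via lactol 23 (not isolated)
Conditions: TEMPO (2,2,6,6-tetramethylpiperidine-1-oxyl, cat.), PhI(OAc)2, CH2Cl2, rt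
Reagents that add atoms: none
Why: Oxoammonium oxidation is selective for the primary alcohol; the hydroxy aldehyde closes with the C6 hydroxyl to lactol 23, which is oxidised to the trans-fused γ-lactone. No base is present, so C11 (from the Roche ester, methyl cis to C8) is not epimerised.

Step 17
Reactants: 24 (3R,6S,7S,9R,11R)-9-acetoxy-3-hydroxygermacra-1(10)Z,4Z-dien-12,6-olide
Product: 25 (3S,6S,7S,9R,11R)-3,9-diacetoxygermacra-1(10)Z,4Z-dien-12,6-olide (target)
Conditions: PPh3, diisopropyl azodicarboxylate, AcOH, toluene, 0 °C → rt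
Reagents that add atoms: acetic acid, CC(=O)O
Why: Mitsunobu esterification: SN2 displacement of the C3 oxyphosphonium ion by acetate should invert C3 from R to S and install the second acetate in the same operation.

## Compound list

1 | (R)-carvone, (5R)-2-methyl-5-(prop-1-en-2-yl)cyclohex-2-en-1-one | CC1=CC[C@@H](C(C)=C)CC1=O | starting material
2 | (5R)-5-(1-hydroperoxy-1-methoxyethyl)-2-methylcyclohex-2-en-1-one (mixture at the side-chain carbon) | CC1=CC[C@@H](C(C)(OC)OO)CC1=O | intermediate
3 | (5R)-5-acetoxy-2-methylcyclohex-2-en-1-one | CC1=CC[C@@H](OC(C)=O)CC1=O | intermediate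
4 | (5R)-5-hydroxy-2-methylcyclohex-2-en-1-one | CC1=CC[C@@H](O)CC1=O | intermediate
5 | (5R)-5-(tert-butyldimethylsilyloxy)-2-methylcyclohex-2-en-1-one | CC1=CC[C@@H](O[Si](C)(C)C(C)(C)C)CC1=O | intermediate
6 | (5R,6S)-5-(tert-butyldimethylsilyloxy)-2,6-dimethylcyclohex-2-en-1-one (6-methyl trans to OTBS) | CC1=CC[C@@H](O[Si](C)(C)C(C)(C)C)[C@H](C)C1=O | intermediate
7 | (5R,6S)-6-allyl-5-(tert-butyldimethylsilyloxy)-2,6-dimethylcyclohex-2-en-1-one (allyl trans, methyl cis to OTBS) | CC1=CC[C@@H](O[Si](C)(C)C(C)(C)C)[C@](C)(CC=C)C1=O | intermediate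
8 | (5R,6S)-5-(tert-butyldimethylsilyloxy)-6-(2,3-dihydroxypropyl)-2,6-dimethylcyclohex-2-en-1-one (mixture at the carbinol) | CC1=CC[C@@H](O[Si](C)(C)C(C)(C)C)[C@](C)(CC(O)CO)C1=O | intermediate
9 | 2-[(1S,6R)-6-(tert-butyldimethylsilyloxy)-1,3-dimethyl-2-oxocyclohex-3-en-1-yl]acetaldehyde | CC1=CC[C@@H](O[Si](C)(C)C(C)(C)C)[C@](C)(CC=O)C1=O | intermediate
10 | (5R,6S)-5-(tert-butyldimethylsilyloxy)-2,6-dimethyl-6-[(E)-2-(triisopropylsilyloxy)ethenyl]cyclohex-2-en-1-one | CC1=CC[C@@H](O[Si](C)(C)C(C)(C)C)[C@](C)(/C=C/O[Si](C(C)C)(C(C)C)C(C)C)C1=O | intermediate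
11 | methyl (S)-3-hydroxy-2-methylpropanoate | COC(=O)[C@@H](C)CO | starting material
12 | methyl (S)-3-(tert-butyldimethylsilyloxy)-2-methylpropanoate | COC(=O)[C@@H](C)CO[Si](C)(C)C(C)(C)C | intermediate
13 | (S)-3-(tert-butyldimethylsilyloxy)-2-methylpropanal | O=C[C@@H](C)CO[Si](C)(C)C(C)(C)C | intermediate
14 | tert-butyl{[(2R,3E)-4-iodo-2-methylbut-3-en-1-yl]oxy}dimethylsilane | I/C=C/[C@@H](C)CO[Si](C)(C)C(C)(C)C | intermediate
15 | [(1E,3R)-4-(tert-butyldimethylsilyloxy)-3-methylbut-1-en-1-yl]lithium | [Li]/C=C/[C@@H](C)CO[Si](C)(C)C(C)(C)C | intermediate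
16 | (1S,5R,6S)-5-(tert-butyldimethylsilyloxy)-1-[(1E,3R)-4-(tert-butyldimethylsilyloxy)-3-methylbut-1-en-1-yl]-2,6-dimethyl-6-[(E)-2-(triisopropylsilyloxy)ethenyl]cyclohex-2-en-1-ol | CC1=CC[C@@H](O[Si](C)(C)C(C)(C)C)[C@](C)(/C=C/O[Si](C(C)C)(C(C)C)C(C)C)[C@]1(O)/C=C/[C@@H](C)CO[Si](C)(C)C(C)(C)C | intermediate
17 | potassium alkoxide of 16 | CC1=CC[C@@H](O[Si](C)(C)C(C)(C)C)[C@](C)(/C=C/O[Si](C(C)C)(C(C)C)C(C)C)[C@]1([O-])/C=C/[C@@H](C)CO[Si](C)(C)C(C)(C)C.[K+] | intermediate
18 | potassium dienolate of 19 (C8=C9 enolate, geometry not specified) | CC(C)(C)[Si](C)(C)O[C@@H]1C/C=C(/C)C([O-])=C[C@@H]([C@@H](C)CO[Si](C)(C)C(C)(C)C)[C@@H](/C=C\1C)O[Si](C(C)C)(C(C)C)C(C)C.[K+] | intermediate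
19 | (2Z,5R,6Z,8S,9S)-5-(tert-butyldimethylsilyloxy)-9-[(2R)-1-(tert-butyldimethylsilyloxy)propan-2-yl]-2,6-dimethyl-8-(triisopropylsilyloxy)cyclodeca-2,6-dien-1-one (3R,6S,7S in germacrane numbering) | CC(C)(C)[Si](C)(C)O[C@@H]1C/C=C(/C)C(=O)C[C@@H]([C@@H](C)CO[Si](C)(C)C(C)(C)C)[C@@H](/C=C\1C)O[Si](C(C)C)(C(C)C)C(C)C | intermediate
20 | (1R,2Z,5R,6Z,8S,9S)-5-(tert-butyldimethylsilyloxy)-9-[(2R)-1-(tert-butyldimethylsilyloxy)propan-2-yl]-2,6-dimethyl-8-(triisopropylsilyloxy)cyclodeca-2,6-dien-1-ol | CC(C)(C)[Si](C)(C)O[C@@H]1C/C=C(/C)[C@H](O)C[C@@H]([C@@H](C)CO[Si](C)(C)C(C)(C)C)[C@@H](/C=C\1C)O[Si](C(C)C)(C(C)C)C(C)C | intermediate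
21 | acetate of 20 | CC(C)(C)[Si](C)(C)O[C@@H]1C/C=C(/C)[C@H](OC(C)=O)C[C@@H]([C@@H](C)CO[Si](C)(C)C(C)(C)C)[C@@H](/C=C\1C)O[Si](C(C)C)(C(C)C)C(C)C | intermediate
22 | (1R,2Z,5R,6Z,8S,9S)-5,8-dihydroxy-9-[(2R)-1-hydroxypropan-2-yl]-2,6-dimethylcyclodeca-2,6-dien-1-yl acetate | O[C@@H]1C/C=C(/C)[C@H](OC(C)=O)C[C@@H]([C@@H](C)CO)[C@@H](/C=C\1C)O | intermediate
23 | (3R,6S,7S,9R,11R)-9-acetoxy-3,12-dihydroxy-6,12-epoxygermacra-1(10)Z,4Z-diene (lactol, mixture at C12) | O[C@@H]1C/C=C(/C)[C@H](OC(C)=O)C[C@@H]2[C@@H](/C=C\1C)OC(O)[C@@H]2C | intermediate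
24 | (3R,6S,7S,9R,11R)-9-acetoxy-3-hydroxygermacra-1(10)Z,4Z-dien-12,6-olide | O[C@@H]1C/C=C(/C)[C@H](OC(C)=O)C[C@@H]2[C@@H](/C=C\1C)OC(=O)[C@@H]2C | intermediate
25 | (3S,6S,7S,9R,11R)-3,9-diacetoxygermacra-1(10)Z,4Z-dien-12,6-olide | CC(=O)O[C@H]1C/C=C(/C)[C@H](OC(C)=O)C[C@@H]2[C@@H](/C=C\1C)OC(=O)[C@@H]2C | target

## Step count and least certain steps

Total: 17 steps. Longest linear sequence: 14 steps (steps 1–7 and 11–17, from 1).

**Step 12 (key step).** Most likely failure: loss of control over the chair, so that the ring-flipped chair gives the E olefin with the opposite C6/C7 pair. A second is migration of the C3 silyl group to the C9 oxide in the crown-ether-separated alkoxide, which would stop the anionic acceleration. Fallback, from 16 back to 19: the rearrangement is run on a neutral species. Compound 16 is silylated (Me3SiCl, imidazole) to trimethylsilyl ether F1, which is heated in toluene at about 200 °C in a sealed, base-washed tube. The thermal oxy-Cope rearrangement should give trimethylsilyl dienol ether F2, and brief methanolysis (K2CO3, MeOH, 0 °C) gives 19. No alkoxide is present, so silyl migration is excluded, and the bulky C9 silyloxy group reinforces the same chair.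

**Step 11.** Most likely failure: poor facial selectivity in the addition to the hindered enone (attack syn to C15 gives the trans-dialkenyl isomer, which cannot give the Z olefin), with γ-deprotonation of the enone as a side path. Fallback, from 13 and 10 back to 16: a slimmer nucleophile is used and the olefin made afterwards. Aldehyde 13 is converted by Ohira–Bestmann homologation (dimethyl (1-diazo-2-oxopropyl)phosphonate, K2CO3, MeOH) into alkyne F3. Its lithium acetylide (n-BuLi, THF, −78 °C) adds to 10 to give propargylic alcohol F4. Trans-hydroalumination with NaAlH2(OCH2CH2OCH3)2 (THF, 0 °C → rt) gives the E allylic alcohol 16.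

**Step 5.** Most likely failure: β-elimination of silyloxide from the fully substituted lithium enolate at the temperature needed for C-allylation (leading to a phenol), or O-allylation. Fallback, from 6 back to 7: the enolate of 6 is trapped at −78 °C (LiN(SiMe3)2, allyl chloroformate) as allyl enol carbonate F5. Decarboxylative Tsuji allylation (Pd(PPh3)4 cat., THF, rt) then delivers the allyl group to C4 anti to OTBS under neutral conditions, giving 7.

**Step 13.** Most likely failure: mismatch between the catalyst and the conformational bias of the twisted ten-membered enone, giving low selectivity or slow reduction. Fallback, from 19 to 25: substrate-controlled Luche reduction (NaBH4, CeCl3·7H2O, MeOH, −78 °C). If it gives the 9R alcohol, this is 20 and the route continues unchanged. If it gives the 9S alcohol F6, this is desilylated (Bu4NF, AcOH) to tetraol F7 and oxidised (TEMPO, PhI(OAc)2) to dihydroxy lactone F8. A double Mitsunobu esterification (PPh3, diisopropyl azodicarboxylate, AcOH) then inverts C3 and C9 together and gives 25.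

**Step 17.** Most likely failure: ionisation of the allylic oxyphosphonium ion, with SN2′ attack, elimination to a diene or partial retention, so that C3 is not cleanly inverted. Fallback, from 24 to 25: 24 is oxidised with Dess–Martin periodinane (NaHCO3, CH2Cl2) to enone F9. Reduction with the (R)-enantiomer of the oxazaborolidine of step 13 and catecholborane gives the 3S alcohol F10 under reagent control. Acetylation (Ac2O, pyridine) gives 25.

## Further compounds

F1 | step 12 | trimethylsilyl ether of 16 | CC1=CC[C@@H](O[Si](C)(C)C(C)(C)C)[C@](C)(/C=C/O[Si](C(C)C)(C(C)C)C(C)C)[C@]1(O[Si](C)(C)C)/C=C/[C@@H](C)CO[Si](C)(C)C(C)(C)C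
F2 | step 12 | trimethylsilyl dienol ether of 19 (C8=C9 geometry not specified) | CC(C)(C)[Si](C)(C)O[C@@H]1C/C=C(/C)C(O[Si](C)(C)C)=C[C@@H]([C@@H](C)CO[Si](C)(C)C(C)(C)C)[C@@H](/C=C\1C)O[Si](C(C)C)(C(C)C)C(C)C
F3 | step 11 | (R)-tert-butyldimethyl[(2-methylbut-3-yn-1-yl)oxy]silane | C#C[C@@H](C)CO[Si](C)(C)C(C)(C)C
F4 | step 11 | propargylic alcohol, the 7,8-alkyne analogue of 16 | CC1=CC[C@@H](O[Si](C)(C)C(C)(C)C)[C@](C)(/C=C/O[Si](C(C)C)(C(C)C)C(C)C)[C@]1(O)C#C[C@@H](C)CO[Si](C)(C)C(C)(C)C
F5 | step 5 | allyl [(3R)-3-(tert-butyldimethylsilyloxy)-2,6-dimethylcyclohexa-1,5-dien-1-yl] carbonate | CC1=CC[C@@H](O[Si](C)(C)C(C)(C)C)C(C)=C1OC(=O)OCC=C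
F6 | step 13 | 9S alcohol, C9 epimer of 20 | CC(C)(C)[Si](C)(C)O[C@@H]1C/C=C(/C)[C@@H](O)C[C@@H]([C@@H](C)CO[Si](C)(C)C(C)(C)C)[C@@H](/C=C\1C)O[Si](C(C)C)(C(C)C)C(C)C
F7 | step 13 | (1S,2Z,5R,6Z,8S,9S)-9-[(2R)-1-hydroxypropan-2-yl]-2,6-dimethylcyclodeca-2,6-diene-1,5,8-triol | O[C@@H]1C/C=C(/C)[C@@H](O)C[C@@H]([C@@H](C)CO)[C@@H](/C=C\1C)O
F8 | step 13 | (3R,6S,7S,9S,11R)-3,9-dihydroxygermacra-1(10)Z,4Z-dien-12,6-olide | O[C@@H]1C/C=C(/C)[C@@H](O)C[C@@H]2[C@@H](/C=C\1C)OC(=O)[C@@H]2C
F9 | step 17 | (6S,7S,9R,11R)-9-acetoxy-3-oxogermacra-1(10)Z,4Z-dien-12,6-olide | O=C1C/C=C(/C)[C@H](OC(C)=O)C[C@@H]2[C@@H](/C=C\1C)OC(=O)[C@@H]2C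
F10 | step 17 | (3S,6S,7S,9R,11R)-9-acetoxy-3-hydroxygermacra-1(10)Z,4Z-dien-12,6-olide | O[C@H]1C/C=C(/C)[C@H](OC(C)=O)C[C@@H]2[C@@H](/C=C\1C)OC(=O)[C@@H]2C
A1 | alternative 1 | 9,10-seco aldehyde/(Z)-iodoalkene: C9 aldehyde, C10 iodide, C3 tert-butyldimethylsilyl ether, lactone in place (3S,6S,7S,11R) | O=CC[C@@H]1[C@@H](/C=C(/C)[C@H](C/C=C(/C)I)O[Si](C)(C)C(C)(C)C)OC(=O)[C@@H]1C
A2 | alternative 2 | cis-fused decalin with C4–C9 bond: C9 tertiary alcohol, C5 mesylate, C3 tert-butyldimethylsilyl ether, trans-lactone on ring B | CC1=CC[C@H](O[Si](C)(C)C(C)(C)C)[C@]2(C)[C@H](OS(C)(=O)=O)[C@H]3OC(=O)[C@H](C)[C@@H]3C[C@]12O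
A3 | alternative 3 | methyl (2Z,5R,6Z,9S,10Z)-2-(bromomethyl)-5,9-bis(tert-butyldimethylsilyloxy)-6,10-dimethyl-12-oxododeca-2,6,10-trienoate | O=C/C=C(/C)[C@@H](O[Si](C)(C)C(C)(C)C)C/C=C(/C)[C@H](O[Si](C)(C)C(C)(C)C)C/C=C(/C(=O)OC)CBr
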